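**Retrosynthetic overview**

Locants used below: ring A = C1–C2–C3(=O)–C4–C5–C10, ring B = C5–C6(OH)–C7–C8(CH3)–C9–C10, C19 = the oxymethylene on C4; the ring-fusion alkene is C5=C10.
Late disconnections: both silyl ethers; the butenolide by B-alkyl Suzuki–Miyaura coupling at a C9 vinyl group; the C19 ester; C19 itself by deconjugative aldol of the C3–C4–C5–C10 dienolate with formaldehyde, anti to an axial C6 silyloxy group; C6–OH by γ-hydroxylation of the dienol ether of a 4-methyl-4-en-3-one.
Key disconnection: ring A of that enone is opened at C1–C2 and C4–C5, a Robinson-type (3+3) annulation of the ring-B 2-methylidene ketone 11 (electrophilic at C1 and C5, released in the flask from ammonium salt 9) with methyl 3-oxopentanoate (nucleophilic at C2, then at C4; its ester is a traceless activating group).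
Enabling feature: the C3 ketone lies 1,5 to C5 through C2–C1–C10, and the C4 quaternary carbon next to the C5=C10 alkene is the α-alkylated, deconjugated form of a C3(=O)–C4=C5 enone, so ring A is a latent 1,5-diketone aldol condensation product.
Ring order: ring B first (organocatalytic Michael/aldol sets C8, vinyl cuprate sets C9), ring A in the key step, the butenolide ring attached preformed at the end.

Key step: step 8

Remark: both enantiomers of 2-[diphenyl(trimethylsilyloxy)methyl]pyrrolidine, methyl 3-oxopentanoate, 3-(4-hydroxyphenyl)propanoic acid and 4-bromofuran-2(5H)-one are taken as commercial; the C10 epimer drawn for 13–18 is the one expected at equilibrium, and this center is erased in step 12.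

**Route**

Step 1
Reactants: 1 propanal; 2 but-3-en-2-one
Product: 3 (2S)-2-methyl-5-oxohexanal
Conditions: (R)-2-[diphenyl(trimethylsilyloxy)methyl]pyrrolidine (5 mol%), ethyl 3,4-dihydroxybenzoate (20 mol%), neat, 4 °C
Reagents that add atoms: none
Why: Enamine-catalysed asymmetric Michael addition, in which the silyl-protected diarylprolinol shields one face of the (E)-enamine of propanal so that the enone is attacked from the open face, which by the usual model for this catalyst enantiomer should set the α-methyl center as (S) (the future C8).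

Step 2
Reactants: 3 (2S)-2-methyl-5-oxohexanal
Product: 4 (4S)-4-methylcyclohex-2-en-1-one
Conditions: 0.1 M aq KOH, n-Bu4NOH (cat.), Et2O–THF, reflux
Reagents that add atoms: none
Why: Intramolecular aldol condensation (6-(enolendo)-exo-trig attack of the methyl ketone enolate on the aldehyde, then E1cB dehydration) should close the ring under dilute two-phase base before the aldehyde α-center epimerizes appreciably, after which that center is no longer α to a carbonyl group.

Step 3
Reactants: 4 (4S)-4-methylcyclohex-2-en-1-one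
Product: 5 trimethyl{[(3R,4S)-3,4-dimethylcyclohex-1-en-1-yl]oxy}silane
Conditions: Me2CuLi, TMSCl, THF, −78 °C; Et3N, pentane work-up
Reagents that add atoms: lithium dimethylcuprate, [Li+].C[Cu-]C; chlorotrimethylsilane, C[Si](C)(C)Cl
Why: Conjugate addition of the cuprate with in situ silylation of the enolate places the missing methyl group on C3 (anti to the 4-methyl group, although this new center is erased in step 4) and stores the enolate regiochemistry needed for the oxidation.

Step 4
Reactants: 5 trimethyl{[(3R,4S)-3,4-dimethylcyclohex-1-en-1-yl]oxy}silane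
Product: 6 (4S)-3,4-dimethylcyclohex-2-en-1-one
Conditions: Pd(OAc)2 (1.05 equiv), MeCN, rt
Reagents that add atoms: none
Why: Saegusa–Ito oxidation, in which palladation of the silyl enol ether at C2 and β-hydride elimination toward C3 regenerate the enone, now β-methylated, without touching the C4 stereocenter.

Step 5
Reactants: 6 (4S)-3,4-dimethylcyclohex-2-en-1-one
Product: 7 {[(3R,4S)-3-ethenyl-3,4-dimethylcyclohex-1-en-1-yl]oxy}trimethylsilane
Conditions: CH2=CHMgBr, CuBr·SMe2 (10 mol%), TMSCl, DMPU, THF, −78 °C; Et3N, pentane work-up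
Reagents that add atoms: vinylmagnesium bromide, C=C[Mg]Br; chlorotrimethylsilane, C[Si](C)(C)Cl
Why: Chlorosilane-accelerated, CuBr·SMe2-catalysed conjugate addition of the vinyl Grignard reagent to the β,β-disubstituted enone, in which the vinyl group should enter anti to the adjacent C4 methyl group (axial attack on the half-chair), setting the quaternary center (future C9) with the two methyl groups cis while the enolate is trapped regiospecifically toward that center.

Step 6
Reactants: 7 {[(3R,4S)-3-ethenyl-3,4-dimethylcyclohex-1-en-1-yl]oxy}trimethylsilane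
Product: 8 (3R,4S)-2-[(dimethylamino)methyl]-3-ethenyl-3,4-dimethylcyclohexan-1-one (both C2 epimers)
Conditions: CH2=NMe2+ I−, CH2Cl2, rt; then aq NaHCO3
Reagents that add atoms: dimethyl(methylidene)ammonium iodide, C=[N+](C)C.[I-]
Why: Mannich reaction of the regiodefined silyl enol ether with the preformed iminium salt attaches the one-carbon unit (future C1) only at the α-carbon next to the quaternary center, and the new stereocenter is of no consequence because it is lost in step 8.

Step 7
Reactants: 8 (3R,4S)-2-[(dimethylamino)methyl]-3-ethenyl-3,4-dimethylcyclohexan-1-one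
Product: 9 {[(2R,3S)-2-ethenyl-2,3-dimethyl-6-oxocyclohexyl]methyl}trimethylammonium iodide (both C1 epimers)
Conditions: MeI, Et2O, rt
Reagents that add atoms: iodomethane, CI
Why: Menshutkin quaternization turns the amine into a leaving group so that the exocyclic enone can be released by mild base in the flask of step 8 and need not be isolated.

Step 8
Reactants: 9 {[(2R,3S)-2-ethenyl-2,3-dimethyl-6-oxocyclohexyl]methyl}trimethylammonium iodide; 10 methyl 3-oxopentanoate
Product: 15 (4aS,5R,6S)-5-ethenyl-1,5,6-trimethyl-4,4a,5,6,7,8-hexahydronaphthalen-2(3H)-one, via methylidene ketone 11 (not isolated), via Michael adduct 12 (not isolated), via bicyclic keto ester 13 (not isolated), via bicyclic keto acid 14 (not isolated)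
Conditions: NaOMe, MeOH, 0 °C → rt; then KOH, H2O–MeOH, reflux; then aq HCl, 50 °C
Reagents that add atoms: none
Why: Methoxide first expels trimethylamine from 9 (E1cB) to give the s-cis enone 11, the ester-stabilized C2 carbanion of 10 adds to its exocyclic CH2 (Michael addition, C1–C2 bond), and in hot aqueous KOH the C4 methylene of the resulting 1,5-diketone 12 adds to the ring-B carbonyl C5 (aldol, C4–C5 bond) and the ketol loses water (E1cB) to the tetrasubstituted enone 13, whose ester is saponified and lost as CO2 on acidification (14 to 15). The closest known reaction type is the Robinson annulation in its Mannich-base methiodide/β-keto ester form, which makes exactly this pair of bonds. Ring A is closed by the aldol step in a 6-(enolendo)-exo-trig mode, the Michael step being intermolecular. The only new stereocenter, C10, is under thermodynamic control through the extended dienolate in the basic medium and should settle with its hydrogen trans to the C9 methyl group (ring-A bond equatorial on a ring-B chair that keeps the C8 methyl equatorial); it is removed again in step 12. The step needs the donor to react at C2 and then at C4 and the aldol to choose C5: the ester makes C2 the only carbon deprotonated by methoxide, and of the possible aldol modes only C4 onto C5 gives a six-membered ketol that can dehydrate, the bridged ketol from C6 onto C3 forming reversibly. The regiodefined exocyclic methylene, fixed by the silyl enol ether of step 5, guarantees that C1 sits on C10 and not on C6.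

Step 9
Reactants: 15 (4aS,5R,6S)-5-ethenyl-1,5,6-trimethyl-4,4a,5,6,7,8-hexahydronaphthalen-2(3H)-one
Product: 16 (4aS,5R,6S)-5-ethenyl-2-ethoxy-1,5,6-trimethyl-3,4,4a,5,6,7-hexahydronaphthalene
Conditions: HC(OEt)3, TsOH·H2O (cat.), EtOH–dioxane, rt; pyridine quench
Reagents that add atoms: triethyl orthoformate, CCOC(OCC)OCC
Why: Acid-catalysed exchange with the orthoformate under equilibrating conditions should give the transoid dienol ether that spans both rings (C3=C4 and C5=C6) in preference to the cisoid diene confined to ring A, as is general for 4-en-3-ones of this type.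

Step 10
Reactants: 16 (4aS,5R,6S)-5-ethenyl-2-ethoxy-1,5,6-trimethyl-3,4,4a,5,6,7-hexahydronaphthalene
Product: 17 (4aS,5R,6S,8S)-5-ethenyl-8-hydroxy-1,5,6-trimethyl-4,4a,5,6,7,8-hexahydronaphthalen-2(3H)-one
Conditions: mCPBA (1.0 equiv), NaHCO3, dioxane–H2O, 0 °C
Reagents that add atoms: 3-chloroperoxybenzoic acid, OOC(=O)c1cccc(Cl)c1; water, O
Why: Vinylogous Rubottom-type oxidation, in which the peracid attacks the diene terminus C6 (the only site that leaves an oxocarbenium ion conjugated with the remaining alkene) axially on the face whose only syn-axial neighbours are hydrogens (chair-like transition state of ring B with the C8 methyl equatorial), which should set the C6 carbinol as required before hydrolysis returns the enone.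

Step 11
Reactants: 17 (4aS,5R,6S,8S)-5-ethenyl-8-hydroxy-1,5,6-trimethyl-4,4a,5,6,7,8-hexahydronaphthalen-2(3H)-one
Product: 18 (4aS,5R,6S,8S)-8-{[tert-butyl(dimethyl)silyl]oxy}-5-ethenyl-1,5,6-trimethyl-4,4a,5,6,7,8-hexahydronaphthalen-2(3H)-one
Conditions: TBSOTf, 2,6-lutidine, CH2Cl2, −78 → 0 °C
Reagents that add atoms: tert-butyldimethylsilyl trifluoromethanesulfonate, CC(C)(C)[Si](C)(C)OS(=O)(=O)C(F)(F)F
Why: Silylation with the reactive triflate protects the hindered axial allylic alcohol and installs the bulky group that steers step 12.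

Step 12
Reactants: 18 (4aS,5R,6S,8S)-8-{[tert-butyl(dimethyl)silyl]oxy}-5-ethenyl-1,5,6-trimethyl-4,4a,5,6,7,8-hexahydronaphthalen-2(3H)-one
Product: 20 (1S,5R,6S,8S)-8-{[tert-butyl(dimethyl)silyl]oxy}-5-ethenyl-1-(hydroxymethyl)-1,5,6-trimethyl-3,4,5,6,7,8-hexahydronaphthalen-2(1H)-one, via potassium dienolate 19 (not isolated)
Conditions: t-BuOK, THF, 0 °C; then CH2O (gas, from paraformaldehyde), −78 °C; AcOH quench at −78 °C
Reagents that add atoms: potassium tert-butoxide, CC(C)(C)[O-].[K+] (potassium held in 19 only); formaldehyde, C=O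
Why: Deconjugative aldol reaction of an extended dienolate, in which t-BuOK should remove the axial C10 hydrogen (aligned with the enone π system) and not the C6 hydrogen (held in the nodal plane because A(1,3) strain with the C4 methyl group keeps the silyloxy group axial), and formaldehyde then adds to C4 of 19 on the face anti to that silyloxy group, which sets the quaternary center and leaves the alkene at C5=C10.

Step 13
Reactants: 21 3-(4-hydroxyphenyl)propanoic acid
Product: 23 3-(4-{[tert-butyl(dimethyl)silyl]oxy}phenyl)propanoic acid, via bis-silyl derivative 22 (not isolated)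
Conditions: TBSCl (2.2 equiv), imidazole, DMF, rt; then AcOH–THF–H2O, rt
Reagents that add atoms: tert-butyl(chloro)dimethylsilane, CC(C)(C)[Si](C)(C)Cl
Why: Silylation of both acidic hydroxyl groups followed by selective hydrolysis of the far more labile silyl ester frees the acid while the phenol stays protected.

Step 14
Reactants: 20 (1S,5R,6S,8S)-8-{[tert-butyl(dimethyl)silyl]oxy}-5-ethenyl-1-(hydroxymethyl)-1,5,6-trimethyl-3,4,5,6,7,8-hexahydronaphthalen-2(1H)-one; 23 3-(4-{[tert-butyl(dimethyl)silyl]oxy}phenyl)propanoic acid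
Product: 24 [(1S,5R,6S,8S)-8-{[tert-butyl(dimethyl)silyl]oxy}-5-ethenyl-1,5,6-trimethyl-2-oxo-1,2,3,4,5,6,7,8-octahydronaphthalen-1-yl]methyl 3-(4-{[tert-butyl(dimethyl)silyl]oxy}phenyl)propanoate
Conditions: EDC·HCl, DMAP, CH2Cl2, rt
Reagents that add atoms: none
Why: Steglich esterification acylates the neopentyl primary alcohol under conditions mild enough to avoid retro-aldol loss of formaldehyde from the β-hydroxy ketone.

Step 15
Reactants: 24 the ester of step 14; 25 4-bromofuran-2(5H)-one
Product: 27 [(1S,5R,6S,8S)-8-{[tert-butyl(dimethyl)silyl]oxy}-1,5,6-trimethyl-2-oxo-5-[2-(5-oxo-2,5-dihydrofuran-3-yl)ethyl]-1,2,3,4,5,6,7,8-octahydronaphthalen-1-yl]methyl 3-(4-{[tert-butyl(dimethyl)silyl]oxy}phenyl)propanoate, via alkylborane 26 (not isolated)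
Conditions: 9-BBN, THF, 0 °C → rt; then 25, Pd(dppf)Cl2 (5 mol%), AsPh3, K3PO4 (aq), DMF–THF, rt
Reagents that add atoms: 9-borabicyclo[3.3.1]nonane, B1C2CCCC1CCC2 (boron held in 26 only)
Why: Anti-Markovnikov hydroboration of the only monosubstituted alkene with the bulky borane (the tetrasubstituted alkene and the hindered α-quaternary ketone should react much more slowly) followed by Pd(dppf)Cl2-catalysed B-alkyl Suzuki–Miyaura coupling with the β-bromobutenolide completes the side chain without touching a stereocenter.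

Step 16
Reactants: 27 the bis-silyl ether of step 15
Product: 28 [(1S,5R,6S,8S)-8-hydroxy-1,5,6-trimethyl-2-oxo-5-[2-(5-oxo-2,5-dihydrofuran-3-yl)ethyl]-1,2,3,4,5,6,7,8-octahydronaphthalen-1-yl]methyl 3-(4-hydroxyphenyl)propanoate (CNP0301014.1)
Conditions: HF·pyridine, pyridine–THF, 0 °C → rt
Reagents that add atoms: none
Why: Fluoride-induced cleavage of both silyl ethers under buffered acidic conditions, which the butenolide, the ester and the allylic alcohol should survive, releases the target.

**Compound list**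

1 | propanal | CCC=O | starting material
2 | but-3-en-2-one | CC(=O)C=C | starting material
3 | (2S)-2-methyl-5-oxohexanal | C[C@H](C=O)CCC(C)=O | intermediate
4 | (4S)-4-methylcyclohex-2-en-1-one | C[C@H]1CCC(=O)C=C1 | intermediate
5 | trimethyl{[(3R,4S)-3,4-dimethylcyclohex-1-en-1-yl]oxy}silane | C[C@H]1CCC(O[Si](C)(C)C)=C[C@@H]1C | intermediate
6 | (4S)-3,4-dimethylcyclohex-2-en-1-one | C[C@H]1CCC(=O)C=C1C | intermediate
7 | {[(3R,4S)-3-ethenyl-3,4-dimethylcyclohex-1-en-1-yl]oxy}trimethylsilane | C[C@H]1CCC(O[Si](C)(C)C)=C[C@]1(C)C=C | intermediate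
8 | (3R,4S)-2-[(dimethylamino)methyl]-3-ethenyl-3,4-dimethylcyclohexan-1-one (C2 epimers) | C[C@H]1CCC(=O)C(CN(C)C)[C@]1(C)C=C | intermediate
9 | {[(2R,3S)-2-ethenyl-2,3-dimethyl-6-oxocyclohexyl]methyl}trimethylammonium iodide (C1 epimers) | C[C@H]1CCC(=O)C(C[N+](C)(C)C)[C@]1(C)C=C.[I-] | intermediate
10 | methyl 3-oxopentanoate | CCC(=O)CC(=O)OC | starting material
11 | (3R,4S)-3-ethenyl-3,4-dimethyl-2-methylidenecyclohexan-1-one | C[C@H]1CCC(=O)C(=C)[C@]1(C)C=C | intermediate
12 | methyl 2-{[(2R,3S)-2-ethenyl-2,3-dimethyl-6-oxocyclohexyl]methyl}-3-oxopentanoate (mixture at the two enolizable centers) | C[C@H]1CCC(=O)C(CC(C(=O)OC)C(=O)CC)[C@]1(C)C=C | intermediate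
13 | methyl (7S,8R,8aS)-8-ethenyl-4,7,8-trimethyl-3-oxo-1,2,3,5,6,7,8,8a-octahydronaphthalene-2-carboxylate (C2 epimers) | C[C@H]1CCC2=C(C)C(=O)C(C(=O)OC)C[C@H]2[C@]1(C)C=C | intermediate
14 | (7S,8R,8aS)-8-ethenyl-4,7,8-trimethyl-3-oxo-1,2,3,5,6,7,8,8a-octahydronaphthalene-2-carboxylic acid (C2 epimers) | C[C@H]1CCC2=C(C)C(=O)C(C(=O)O)C[C@H]2[C@]1(C)C=C | intermediate
15 | (4aS,5R,6S)-5-ethenyl-1,5,6-trimethyl-4,4a,5,6,7,8-hexahydronaphthalen-2(3H)-one | C[C@H]1CCC2=C(C)C(=O)CC[C@H]2[C@]1(C)C=C | intermediate
16 | (4aS,5R,6S)-5-ethenyl-2-ethoxy-1,5,6-trimethyl-3,4,4a,5,6,7-hexahydronaphthalene | C[C@H]1CC=C2C(C)=C(OCC)CC[C@H]2[C@]1(C)C=C | intermediate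
17 | (4aS,5R,6S,8S)-5-ethenyl-8-hydroxy-1,5,6-trimethyl-4,4a,5,6,7,8-hexahydronaphthalen-2(3H)-one | C[C@H]1C[C@H](O)C2=C(C)C(=O)CC[C@H]2[C@]1(C)C=C | intermediate
18 | (4aS,5R,6S,8S)-8-{[tert-butyl(dimethyl)silyl]oxy}-5-ethenyl-1,5,6-trimethyl-4,4a,5,6,7,8-hexahydronaphthalen-2(3H)-one | C[C@H]1C[C@H](O[Si](C)(C)C(C)(C)C)C2=C(C)C(=O)CC[C@H]2[C@]1(C)C=C | intermediate
19 | potassium (5R,6S,8S)-8-{[tert-butyl(dimethyl)silyl]oxy}-5-ethenyl-1,5,6-trimethyl-3,4,5,6,7,8-hexahydronaphthalen-2-olate | C[C@H]1C[C@H](O[Si](C)(C)C(C)(C)C)C2=C(CCC([O-])=C2C)[C@]1(C)C=C.[K+] | intermediate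
20 | (1S,5R,6S,8S)-8-{[tert-butyl(dimethyl)silyl]oxy}-5-ethenyl-1-(hydroxymethyl)-1,5,6-trimethyl-3,4,5,6,7,8-hexahydronaphthalen-2(1H)-one | C[C@H]1C[C@H](O[Si](C)(C)C(C)(C)C)C2=C(CCC(=O)[C@]2(C)CO)[C@]1(C)C=C | intermediate
21 | 3-(4-hydroxyphenyl)propanoic acid | OC(=O)CCc1ccc(O)cc1 | starting material
22 | tert-butyl(dimethyl)silyl 3-(4-{[tert-butyl(dimethyl)silyl]oxy}phenyl)propanoate | CC(C)(C)[Si](C)(C)OC(=O)CCc1ccc(O[Si](C)(C)C(C)(C)C)cc1 | intermediate
23 | 3-(4-{[tert-butyl(dimethyl)silyl]oxy}phenyl)propanoic acid | OC(=O)CCc1ccc(O[Si](C)(C)C(C)(C)C)cc1 | intermediate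
24 | [(1S,5R,6S,8S)-8-{[tert-butyl(dimethyl)silyl]oxy}-5-ethenyl-1,5,6-trimethyl-2-oxo-1,2,3,4,5,6,7,8-octahydronaphthalen-1-yl]methyl 3-(4-{[tert-butyl(dimethyl)silyl]oxy}phenyl)propanoate | C[C@H]1C[C@H](O[Si](C)(C)C(C)(C)C)C2=C(CCC(=O)[C@]2(C)COC(=O)CCc2ccc(O[Si](C)(C)C(C)(C)C)cc2)[C@]1(C)C=C | intermediate
25 | 4-bromofuran-2(5H)-one | O=C1C=C(Br)CO1 | starting material
26 | [(1S,5R,6S,8S)-5-[2-(9-borabicyclo[3.3.1]nonan-9-yl)ethyl]-8-{[tert-butyl(dimethyl)silyl]oxy}-1,5,6-trimethyl-2-oxo-1,2,3,4,5,6,7,8-octahydronaphthalen-1-yl]methyl 3-(4-{[tert-butyl(dimethyl)silyl]oxy}phenyl)propanoate | C[C@H]1C[C@H](O[Si](C)(C)C(C)(C)C)C2=C(CCC(=O)[C@]2(C)COC(=O)CCc2ccc(O[Si](C)(C)C(C)(C)C)cc2)[C@]1(C)CCB1C2CCCC1CCC2 | intermediate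
27 | [(1S,5R,6S,8S)-8-{[tert-butyl(dimethyl)silyl]oxy}-1,5,6-trimethyl-2-oxo-5-[2-(5-oxo-2,5-dihydrofuran-3-yl)ethyl]-1,2,3,4,5,6,7,8-octahydronaphthalen-1-yl]methyl 3-(4-{[tert-butyl(dimethyl)silyl]oxy}phenyl)propanoate | C[C@H]1C[C@H](O[Si](C)(C)C(C)(C)C)C2=C(CCC(=O)[C@]2(C)COC(=O)CCc2ccc(O[Si](C)(C)C(C)(C)C)cc2)[C@]1(C)CCC1=CC(=O)OC1 | intermediate
28 | [(1S,5R,6S,8S)-8-hydroxy-1,5,6-trimethyl-2-oxo-5-[2-(5-oxo-2,5-dihydrofuran-3-yl)ethyl]-1,2,3,4,5,6,7,8-octahydronaphthalen-1-yl]methyl 3-(4-hydroxyphenyl)propanoate | C[C@H]1C[C@H](O)C2=C(CCC(=O)[C@]2(C)COC(=O)CCc2ccc(O)cc2)[C@]1(C)CCC1=CC(=O)OC1 | target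

**Step count and risks**

Total step count: 16. Longest linear sequence: 15 steps (steps 1–12 and 14–16; step 13 is a one-step side branch).

Step 12 (most at risk). The base may deprotonate at C2 to give the cross-conjugated enolate, or the aldolate may revert by loss of formaldehyde before the quench; either would lower the yield of the quaternary center. Fallback: setting out from 18, thermodynamic silylation (TMSCl, NaI, Et3N, MeCN, 40 °C) should give the isolable silyl dienol ether F1, whose constitution can be checked before use. A Mukaiyama aldol reaction of the silyl dienol ether F1 with aqueous formaldehyde (Yb(OTf)3, THF–H2O, rt) would then form the C4–C19 bond under acidic, irreversible conditions and come back to the route at 20. Attack at the γ-carbon is disfavoured because C10 is fully substituted and flanked by the C9 quaternary carbon, and the facial argument of step 12 is unchanged.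

Step 10. Poor facial selectivity of the peracid at the diene terminus would give the C6 epimer. Fallback: setting out from 16, if the oxidation delivers mainly the equatorial alcohol F2, a Mitsunobu reaction (4-nitrobenzoic acid, PPh3, DIAD, THF, 0 °C → rt) should invert it to the axial 4-nitrobenzoate F3. Methanolysis of the axial 4-nitrobenzoate F3 (K2CO3, MeOH, 0 °C) then comes back to the route at 17.

Step 15. The dialkylborane may reduce the C3 ketone in competition with hydroboration, and the alkylborane may suffer protodeboronation under the aqueous base. Fallback: setting out from 24, hydroboration with pinacolborane catalysed by [Ir(cod)Cl]2/dppm (CH2Cl2, rt), a system expected to tolerate the ketone, should give the isolable pinacol boronate F4. Suzuki–Miyaura coupling of the pinacol boronate F4 with 25 (Pd(OAc)2, RuPhos, K3PO4, toluene–H2O, 80 °C) then comes back to the route at 27.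

Further compounds
F1 | step 12 | trimethylsilyl dienol ether of 18 (2-trimethylsilyloxy-1,8a-diene, 8-silyloxy group retained) | C[C@H]1C[C@H](O[Si](C)(C)C(C)(C)C)C2=C(CCC(O[Si](C)(C)C)=C2C)[C@]1(C)C=C
F2 | step 10 | (4aS,5R,6S,8R)-5-ethenyl-8-hydroxy-1,5,6-trimethyl-4,4a,5,6,7,8-hexahydronaphthalen-2(3H)-one (8-epimer of 17) | C[C@H]1C[C@@H](O)C2=C(C)C(=O)CC[C@H]2[C@]1(C)C=C
F3 | step 10 | 4-nitrobenzoate ester of 17 (8S) | C[C@H]1C[C@H](OC(=O)c3ccc(cc3)[N+](=O)[O-])C2=C(C)C(=O)CC[C@H]2[C@]1(C)C=C
F4 | step 15 | pinacol boronate from anti-Markovnikov hydroboration of the vinyl group of 24 | C[C@H]1C[C@H](O[Si](C)(C)C(C)(C)C)C2=C(CCC(=O)[C@]2(C)COC(=O)CCc2ccc(O[Si](C)(C)C(C)(C)C)cc2)[C@]1(C)CCB1OC(C)(C)C(C)(C)O1
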